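Betaethrin A (22) is reached by chemoselective acetylation of the primary alcohol of triol 21, after the ring A ester exchange (tert-butyl to methyl), O-debenzylation and removal of the side-chain silyl ether.
Ring B is made as a saturated ring and aromatised late: its oxygens on C2' (OH) and C4' (OMe) stand 1,3 across C3'–H and are read as the two carbonyls of cyclohexane-1,3-dione 12, C1' (the diaryl ether carbon) is the α-carbon of an aryloxyacetone, and C6' carries the CH2O arm.
Dione 12 comes from aryloxyacetone 5 and methyl (E)-4-silyloxybut-2-enoate 10 by a Michael–Claisen annulation (C1'–C6', then C3'–C4'); the C4' carbonyl is then fixed as methyl enol ether 13 and the ring dehydrogenated to phenol 17.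
Ketone 5 comes from ring A phenol 3 and chloroacetone, so the diaryl ether C–O bond is made by simple alkylation; 3 comes from 2,6-dihydroxy-4-methylbenzoic acid 1, and 10 from glycolaldehyde dimer 6 and ylide 7.
Ring A is bought intact; ring B is the only ring formed (step 6) and becomes aromatic in step 8. The ring A carboxyl travels as a tert-butyl ester, and the arm oxygen as a tert-butyldiphenylsilyl (TBDPS) ether because the final CH2OAc is a benzylic ester and must follow the hydrogenolysis.

Key step: step 6

Remark: compounds 11 to 15 are racemic and one enantiomer is drawn; both ring B stereocentres are removed in step 8 and the target is achiral. Ring B atoms are numbered C1' (ether carbon) to C6' (carbon bearing CH2O) throughout.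

Step 1
Reactants: 1 2,6-dihydroxy-4-methylbenzoic acid
Product: 2 tert-butyl 2,6-dihydroxy-4-methylbenzoate
Conditions: tert-butyl 2,2,2-trichloroacetimidate (2 equiv), THF/cyclohexane, rt
Reagents that add atoms: tert-butyl 2,2,2-trichloroacetimidate, CC(C)(C)OC(=N)C(Cl)(Cl)Cl
Why: Acid-promoted O-alkylation by a trichloroacetimidate: the strongly acidic 2,6-dihydroxybenzoic acid protonates the imidate and its carboxylate captures the tert-butyl cation at room temperature, which avoids decarboxylation and leaves the hydrogen-bonded phenols untouched.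

Step 2
Reactants: 2 tert-butyl 2,6-dihydroxy-4-methylbenzoate
Product: 3 tert-butyl 2-(benzyloxy)-6-hydroxy-4-methylbenzoate
Conditions: BnBr (1.0 equiv), K2CO3, acetone, rt to 50 °C
Reagents that add atoms: benzyl bromide, BrCc1ccccc1
Why: Williamson ether synthesis with one equivalent of halide; after the first alkylation the remaining hydroxyl is held in a hydrogen bond to the ester carbonyl and reacts much more slowly, so the monoether should predominate.

Step 3
Reactants: 3 tert-butyl 2-(benzyloxy)-6-hydroxy-4-methylbenzoate; 4 chloroacetone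
Product: 5 tert-butyl 2-(benzyloxy)-4-methyl-6-(2-oxopropoxy)benzoate
Conditions: K2CO3, KI (cat.), acetone, reflux
Reagents that add atoms: none
Why: Williamson alkylation of the remaining phenoxide, with chloroacetone activated in situ as iodoacetone (Finkelstein exchange); the mild carbonate base and the bulky tert-butyl ester should keep the aryloxy ketone from cyclising onto the ester.

Step 4
Reactants: 6 glycolaldehyde dimer (1,4-dioxane-2,5-diol); 7 methyl (triphenylphosphoranylidene)acetate
Product: 9 methyl (E)-4-hydroxybut-2-enoate, via glycolaldehyde 8 (not isolated)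
Conditions: THF, reflux
Reagents that add atoms: none
Why: Wittig olefination with a stabilised ylide, which is (E)-selective; the dimer releases monomeric glycolaldehyde on heating.

Step 5
Reactants: 9 methyl (E)-4-hydroxybut-2-enoate
Product: 10 methyl (E)-4-[(tert-butyldiphenylsilyl)oxy]but-2-enoate
Conditions: TBDPSCl, imidazole, CH2Cl2, 0 °C to rt
Reagents that add atoms: tert-butyl(chloro)diphenylsilane, CC(C)(C)[Si](Cl)(c1ccccc1)c1ccccc1
Why: Imidazole-mediated silylation of a primary alcohol; the TBDPS ether tolerates the base, acid and hydrogenolysis steps ahead and is removed by fluoride, which avoids the ambiguous hydrogenolysis of a benzyl ether on a benzylic oxygen.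

Step 6
Reactants: 5 tert-butyl 2-(benzyloxy)-4-methyl-6-(2-oxopropoxy)benzoate; 10 methyl (E)-4-[(tert-butyldiphenylsilyl)oxy]but-2-enoate
Product: 12 tert-butyl 2-(benzyloxy)-6-[(trans-6-{[(tert-butyldiphenylsilyl)oxy]methyl}-2,4-dioxocyclohexyl)oxy]-4-methylbenzoate (racemic), via Michael adduct keto ester 11 (not isolated)
Conditions: KOtBu (1.2 equiv), THF, −20 °C; then 10 added slowly, −20 °C to rt; cold 1 M HCl work-up
Reagents that add atoms: none
Why: tert-Butoxide enolises 5 reversibly, and the enolate at the ArO–CH2 carbon, favoured because the aryloxy group acidifies that position, adds to the β-carbon of 10 to form C1'–C6'; after proton transfer the methyl ketone enolate attacks the methyl ester in a 6-exo-trig Claisen closure that forms C3'–C4' and ring B as its saturated dione. The closest known reaction type is the one-pot consecutive Michael–Claisen synthesis of cyclohexane-1,3-diones from substituted acetones and α,β-unsaturated esters, in which the expelled methoxide deprotonates the acidic dione and so pulls the reversible Michael and Claisen steps forward. The two new stereocentres (C1' and C6') are set without any chiral control element; C1' is α to a ketone and should epimerise under the basic conditions to the trans diequatorial arrangement, and both centres are erased in step 8, so 12 is carried as the racemate. The step needs addition through the oxygen-bearing carbon and not through the methyl group, which the higher acidity of the ArO–CH2 site under equilibrating conditions should secure, and it must outrun Dieckmann attack of that carbanion on the ring A carboxyl, which the doubly ortho-substituted tert-butyl ester with its poor leaving group should suppress. Preforming the enolate of 5 at low temperature before 10 is added keeps free alkoxide low and should limit γ-deprotonation of the 4-silyloxy enoate.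

Step 7
Reactants: 12 tert-butyl 2-(benzyloxy)-6-[(trans-6-{[(tert-butyldiphenylsilyl)oxy]methyl}-2,4-dioxocyclohexyl)oxy]-4-methylbenzoate
Product: 13 tert-butyl 2-(benzyloxy)-6-[(trans-6-{[(tert-butyldiphenylsilyl)oxy]methyl}-4-methoxy-2-oxocyclohex-3-en-1-yl)oxy]-4-methylbenzoate (racemic)
Conditions: TsOH·H2O (cat.), MeOH, rt
Reagents that add atoms: methanol, CO
Why: Acid-catalysed enol etherification of a cyclic 1,3-dione: methanol condenses at the C4' carbonyl, which is remote from the aryloxy-bearing C1' and less hindered, and because the reaction is reversible the vinylogous ester free of allylic strain between OMe and the C1' substituent should accumulate.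

Step 8
Reactants: 13 tert-butyl 2-(benzyloxy)-6-[(trans-6-{[(tert-butyldiphenylsilyl)oxy]methyl}-4-methoxy-2-oxocyclohex-3-en-1-yl)oxy]-4-methylbenzoate
Product: 17 tert-butyl 2-(benzyloxy)-6-(2-{[(tert-butyldiphenylsilyl)oxy]methyl}-6-hydroxy-4-methoxyphenoxy)-4-methylbenzoate, via α-phenylselanyl ketone 14 (not isolated), via selenoxide 15 (not isolated), via cyclohexadienone 16 (not isolated)
Conditions: LiN(iPr)2 (1.1 equiv), THF, −78 °C; PhSeBr, −78 °C; then 30% H2O2, pyridine, CH2Cl2, 0 °C to rt
Reagents that add atoms: none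
Why: Selenoxide dehydrogenation of a vinylogous ester: kinetic α'-deprotonation at C1' (axial hydrogen, acidified by the aryloxy group), selenenylation anti to the neighbouring silyloxymethyl group so that selenium sits cis to H–C6', then selenoxide syn-elimination to the cross-conjugated dienone, which tautomerises to the C2' phenol; the tert-butyl ester keeps the C1' enolate from closing onto the ring A carboxyl.

Step 9
Reactants: 17 tert-butyl 2-(benzyloxy)-6-(2-{[(tert-butyldiphenylsilyl)oxy]methyl}-6-hydroxy-4-methoxyphenoxy)-4-methylbenzoate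
Product: 18 2-(benzyloxy)-6-(2-{[(tert-butyldiphenylsilyl)oxy]methyl}-6-hydroxy-4-methoxyphenoxy)-4-methylbenzoic acid
Conditions: CF3CO2H/CH2Cl2 (1:4), 0 °C to rt
Reagents that add atoms: none
Why: Acidolysis of the tert-butyl ester through the tert-butyl cation (lost as isobutene), which should leave the benzyl, methyl and aryl ethers and the acid-robust TBDPS ether intact; both positions ortho to the ether oxygen on ring B are substituted, so no xanthone can form.

Step 10
Reactants: 18 2-(benzyloxy)-6-(2-{[(tert-butyldiphenylsilyl)oxy]methyl}-6-hydroxy-4-methoxyphenoxy)-4-methylbenzoic acid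
Product: 19 methyl 2-(benzyloxy)-6-(2-{[(tert-butyldiphenylsilyl)oxy]methyl}-6-hydroxy-4-methoxyphenoxy)-4-methylbenzoate
Conditions: MeI, KHCO3, DMF, rt
Reagents that add atoms: iodomethane, CI
Why: SN2 O-alkylation of the carboxylate, which is insensitive to the two ortho substituents that would block Fischer esterification; hydrogencarbonate is too weak a base to ionise the ring B phenol, so only the acid should be methylated.

Step 11
Reactants: 19 methyl 2-(benzyloxy)-6-(2-{[(tert-butyldiphenylsilyl)oxy]methyl}-6-hydroxy-4-methoxyphenoxy)-4-methylbenzoate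
Product: 20 methyl 2-(2-{[(tert-butyldiphenylsilyl)oxy]methyl}-6-hydroxy-4-methoxyphenoxy)-6-hydroxy-4-methylbenzoate
Conditions: H2 (1 atm), 10% Pd/C, EtOAc, rt
Reagents that add atoms: none
Why: Catalytic hydrogenolysis of the aryl benzyl ether, which is fast under neutral conditions while the benzylic silyl ether is cleaved far more slowly; it is placed before acetylation because the final CH2OAc is itself a hydrogenolysable benzylic ester.

Step 12
Reactants: 20 methyl 2-(2-{[(tert-butyldiphenylsilyl)oxy]methyl}-6-hydroxy-4-methoxyphenoxy)-6-hydroxy-4-methylbenzoate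
Product: 21 methyl 2-hydroxy-6-[2-hydroxy-6-(hydroxymethyl)-4-methoxyphenoxy]-4-methylbenzoate
Conditions: Bu4NF, AcOH, THF, 0 °C to rt
Reagents that add atoms: none
Why: Fluoride-driven desilylation (formation of the strong Si–F bond); acetic acid buffers the medium so that no alkoxide or phenoxide attacks the methyl ester.

Step 13
Reactants: 21 methyl 2-hydroxy-6-[2-hydroxy-6-(hydroxymethyl)-4-methoxyphenoxy]-4-methylbenzoate
Product: 22 betaethrin A, methyl 2-[2-(acetoxymethyl)-6-hydroxy-4-methoxyphenoxy]-6-hydroxy-4-methylbenzoate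
Conditions: AcCl (1.05 equiv), 2,4,6-collidine, CH2Cl2, −78 °C
Reagents that add atoms: acetyl chloride, CC(Cl)=O
Why: Chemoselective acylation with an acid chloride and a weak hindered pyridine base at low temperature: the primary benzylic alcohol is the most nucleophilic hydroxyl, the ring A phenol is locked in a hydrogen bond to the ester, and the ring B phenol is crowded by the diaryl ether and not ionised by collidine.

Compound list
1 | 2,6-dihydroxy-4-methylbenzoic acid | Cc1cc(O)c(C(=O)O)c(O)c1 | starting material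
2 | tert-butyl 2,6-dihydroxy-4-methylbenzoate | Cc1cc(O)c(C(=O)OC(C)(C)C)c(O)c1 | intermediate
3 | tert-butyl 2-(benzyloxy)-6-hydroxy-4-methylbenzoate | Cc1cc(O)c(C(=O)OC(C)(C)C)c(OCc2ccccc2)c1 | intermediate
4 | chloroacetone (1-chloropropan-2-one) | CC(=O)CCl | starting material
5 | tert-butyl 2-(benzyloxy)-4-methyl-6-(2-oxopropoxy)benzoate | CC(=O)COc1cc(C)cc(OCc2ccccc2)c1C(=O)OC(C)(C)C | intermediate
6 | glycolaldehyde dimer (1,4-dioxane-2,5-diol) | OC1COC(O)CO1 | starting material
7 | methyl (triphenylphosphoranylidene)acetate | COC(=O)C=P(c1ccccc1)(c1ccccc1)c1ccccc1 | starting material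
8 | glycolaldehyde (2-hydroxyacetaldehyde; not isolated) | OCC=O | intermediate
9 | methyl (E)-4-hydroxybut-2-enoate | COC(=O)/C=C/CO | intermediate
10 | methyl (E)-4-[(tert-butyldiphenylsilyl)oxy]but-2-enoate | COC(=O)/C=C/CO[Si](c1ccccc1)(c1ccccc1)C(C)(C)C | intermediate
11 | methyl 4-[3-(benzyloxy)-2-(tert-butoxycarbonyl)-5-methylphenoxy]-3-{[(tert-butyldiphenylsilyl)oxy]methyl}-5-oxohexanoate (Michael adduct; racemic, both diastereomers, stereocentres left undefined; not isolated) | COC(=O)CC(CO[Si](c1ccccc1)(c1ccccc1)C(C)(C)C)C(Oc1cc(C)cc(OCc2ccccc2)c1C(=O)OC(C)(C)C)C(C)=O | intermediate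
12 | tert-butyl 2-(benzyloxy)-6-[(trans-6-{[(tert-butyldiphenylsilyl)oxy]methyl}-2,4-dioxocyclohexyl)oxy]-4-methylbenzoate (racemic; aryloxy and silyloxymethyl trans) | CC(C)(C)OC(=O)c1c(OCc2ccccc2)cc(C)cc1O[C@@H]1C(=O)CC(=O)C[C@H]1CO[Si](c1ccccc1)(c1ccccc1)C(C)(C)C | intermediate
13 | tert-butyl 2-(benzyloxy)-6-[(trans-6-{[(tert-butyldiphenylsilyl)oxy]methyl}-4-methoxy-2-oxocyclohex-3-en-1-yl)oxy]-4-methylbenzoate (racemic) | CC(C)(C)OC(=O)c1c(OCc2ccccc2)cc(C)cc1O[C@@H]1C(=O)C=C(OC)C[C@H]1CO[Si](c1ccccc1)(c1ccccc1)C(C)(C)C | intermediate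
14 | tert-butyl 2-(benzyloxy)-6-{[6-{[(tert-butyldiphenylsilyl)oxy]methyl}-4-methoxy-2-oxo-1-(phenylselanyl)cyclohex-3-en-1-yl]oxy}-4-methylbenzoate (racemic; PhSe trans to the silyloxymethyl group, cis to H–C6'; not isolated) | CC(C)(C)OC(=O)c1c(OCc2ccccc2)cc(C)cc1O[C@@]1([Se]c2ccccc2)C(=O)C=C(OC)C[C@H]1CO[Si](c1ccccc1)(c1ccccc1)C(C)(C)C | intermediate
15 | selenoxide of 14 (racemic; mixture at selenium; not isolated) | CC(C)(C)OC(=O)c1c(OCc2ccccc2)cc(C)cc1O[C@@]1([Se](=O)c2ccccc2)C(=O)C=C(OC)C[C@H]1CO[Si](c1ccccc1)(c1ccccc1)C(C)(C)C | intermediate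
16 | tert-butyl 2-(benzyloxy)-6-[(2-{[(tert-butyldiphenylsilyl)oxy]methyl}-4-methoxy-6-oxocyclohexa-1,4-dien-1-yl)oxy]-4-methylbenzoate (dienone tautomer of 17; not isolated) | CC(C)(C)OC(=O)c1c(OCc2ccccc2)cc(C)cc1OC1=C(CO[Si](c2ccccc2)(c2ccccc2)C(C)(C)C)CC(OC)=CC1=O | intermediate
17 | tert-butyl 2-(benzyloxy)-6-(2-{[(tert-butyldiphenylsilyl)oxy]methyl}-6-hydroxy-4-methoxyphenoxy)-4-methylbenzoate | CC(C)(C)OC(=O)c1c(OCc2ccccc2)cc(C)cc1Oc1c(O)cc(OC)cc1CO[Si](c1ccccc1)(c1ccccc1)C(C)(C)C | intermediate
18 | 2-(benzyloxy)-6-(2-{[(tert-butyldiphenylsilyl)oxy]methyl}-6-hydroxy-4-methoxyphenoxy)-4-methylbenzoic acid | OC(=O)c1c(OCc2ccccc2)cc(C)cc1Oc1c(O)cc(OC)cc1CO[Si](c1ccccc1)(c1ccccc1)C(C)(C)C | intermediate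
19 | methyl 2-(benzyloxy)-6-(2-{[(tert-butyldiphenylsilyl)oxy]methyl}-6-hydroxy-4-methoxyphenoxy)-4-methylbenzoate | COC(=O)c1c(OCc2ccccc2)cc(C)cc1Oc1c(O)cc(OC)cc1CO[Si](c1ccccc1)(c1ccccc1)C(C)(C)C | intermediate
20 | methyl 2-(2-{[(tert-butyldiphenylsilyl)oxy]methyl}-6-hydroxy-4-methoxyphenoxy)-6-hydroxy-4-methylbenzoate | COC(=O)c1c(O)cc(C)cc1Oc1c(O)cc(OC)cc1CO[Si](c1ccccc1)(c1ccccc1)C(C)(C)C | intermediate
21 | methyl 2-hydroxy-6-[2-hydroxy-6-(hydroxymethyl)-4-methoxyphenoxy]-4-methylbenzoate | COC(=O)c1c(O)cc(C)cc1Oc1c(O)cc(OC)cc1CO | intermediate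
22 | betaethrin A, methyl 2-[2-(acetoxymethyl)-6-hydroxy-4-methoxyphenoxy]-6-hydroxy-4-methylbenzoate | COC(=O)c1c(O)cc(C)cc1Oc1c(O)cc(OC)cc1COC(C)=O | target

Total step count: 13. Longest linear sequence: 11 steps (steps 1, 2, 3 and 6 to 13, from acid 1 to target 22).

Steps most likely to fail

Step 6 (key step). The conjugate addition may run through the methyl-side enolate and lead to the 2-aryloxy dione, the enoate may be consumed by γ-deprotonation and double-bond migration, or the hindered secondary carbanion may add slowly and revert by retro-Michael reaction. The fallback sets out from phenol 3 and dimer 6 and returns at dione 12; it gives the nucleophile a single, doubly activated acidic site and uses an enone as acceptor. Phenol 3 would be alkylated with dimethyl bromomalonate (K2CO3, acetone) to dimethyl 2-[3-(benzyloxy)-2-(tert-butoxycarbonyl)-5-methylphenoxy]propanedioate F1. Dimer 6 and 1-(triphenylphosphoranylidene)propan-2-one would give (E)-5-hydroxypent-3-en-2-one F2, which is silylated (tert-butyl(chloro)diphenylsilane, imidazole) to (E)-5-[(tert-butyldiphenylsilyl)oxy]pent-3-en-2-one F3. Catalytic Cs2CO3 in MeCN should add the malonate carbon of F1 to the β-carbon of F3 (again the C1'–C6' bond) to give dimethyl 2-aryloxy-2-(1-silyloxy-4-oxopentan-2-yl)propanedioate F4. NaOMe in MeOH would then close the methyl ketone enolate onto one malonate ester (C2'–C3' bond, the classical malonate–enone dione synthesis) to methyl 1-aryloxy-2,4-dioxo-6-(silyloxymethyl)cyclohexane-1-carboxylate F5. Krapcho dealkoxycarbonylation (LiCl, wet DMSO, heat) removes the extra ester and delivers 12.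

Step 7. Methanol may also condense at the carbonyl next to the aryloxy carbon, so that the two vinylogous esters form with poor regiocontrol. The fallback sets out from dione 12 and returns at phenol 17, bypassing 13 and step 8; the two oxygens are told apart after aromatisation instead. Dione 12 would be silylated twice (TMSOTf, Et3N, CH2Cl2) to the bis(trimethylsilyl) dienol ether F6, which DDQ should dehydrogenate to the resorcinol bis(trimethylsilyl) ether F7. Dilute aqueous citric acid in THF would free the resorcinol, tert-butyl 2-(benzyloxy)-6-(2-{[(tert-butyldiphenylsilyl)oxy]methyl}-4,6-dihydroxyphenoxy)-4-methylbenzoate F8, without touching the TBDPS ether. One equivalent of MeI with K2CO3 in acetone should then methylate the C4' hydroxyl, which has two unsubstituted neighbours, in preference to the C2' hydroxyl crowded by the diaryl ether, giving 17.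

Step 8. Enolisation or selenenylation at the crowded, fully substituted aryloxy carbon may be sluggish, selenium may enter cis to the silyloxymethyl group so that no syn β-hydrogen is available for elimination, or the peroxide and seleninic acid mixture may over-oxidise the electron-rich phenol as it forms. The fallback sets out from enone 13 and returns at phenol 17; it dehydrogenates without strong base or selenium. Soft enolisation of 13 (TMSOTf, Et3N, CH2Cl2, 0 °C) would give the trimethylsilyl dienol ether F9 (either dienol regioisomer serves). DDQ should remove hydride and a proton to give the aryl trimethylsilyl ether F10, and dilute aqueous citric acid hydrolyses it to 17.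

Further compounds
F1 | step 6 | dimethyl 2-[3-(benzyloxy)-2-(tert-butoxycarbonyl)-5-methylphenoxy]propanedioate | COC(=O)C(Oc1cc(C)cc(OCc2ccccc2)c1C(=O)OC(C)(C)C)C(=O)OC
F2 | step 6 | (E)-5-hydroxypent-3-en-2-one | CC(=O)/C=C/CO
F3 | step 6 | (E)-5-[(tert-butyldiphenylsilyl)oxy]pent-3-en-2-one | CC(=O)/C=C/CO[Si](c1ccccc1)(c1ccccc1)C(C)(C)C
F4 | step 6 | dimethyl 2-[3-(benzyloxy)-2-(tert-butoxycarbonyl)-5-methylphenoxy]-2-{1-[(tert-butyldiphenylsilyl)oxy]-4-oxopentan-2-yl}propanedioate (racemic) | COC(=O)C(Oc1cc(C)cc(OCc2ccccc2)c1C(=O)OC(C)(C)C)(C(=O)OC)C(CO[Si](c1ccccc1)(c1ccccc1)C(C)(C)C)CC(C)=O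
F5 | step 6 | methyl 1-[3-(benzyloxy)-2-(tert-butoxycarbonyl)-5-methylphenoxy]-6-{[(tert-butyldiphenylsilyl)oxy]methyl}-2,4-dioxocyclohexane-1-carboxylate (racemic, diastereomer mixture) | COC(=O)C1(Oc2cc(C)cc(OCc3ccccc3)c2C(=O)OC(C)(C)C)C(=O)CC(=O)CC1CO[Si](c1ccccc1)(c1ccccc1)C(C)(C)C
F6 | step 7 | tert-butyl 2-(benzyloxy)-6-[(trans-6-{[(tert-butyldiphenylsilyl)oxy]methyl}-2,4-bis[(trimethylsilyl)oxy]cyclohexa-2,4-dien-1-yl)oxy]-4-methylbenzoate (racemic) | CC(C)(C)OC(=O)c1c(OCc2ccccc2)cc(C)cc1O[C@@H]1C(O[Si](C)(C)C)=CC(O[Si](C)(C)C)=C[C@H]1CO[Si](c1ccccc1)(c1ccccc1)C(C)(C)C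
F7 | step 7 | tert-butyl 2-(benzyloxy)-6-(2-{[(tert-butyldiphenylsilyl)oxy]methyl}-4,6-bis[(trimethylsilyl)oxy]phenoxy)-4-methylbenzoate | CC(C)(C)OC(=O)c1c(OCc2ccccc2)cc(C)cc1Oc1c(O[Si](C)(C)C)cc(O[Si](C)(C)C)cc1CO[Si](c1ccccc1)(c1ccccc1)C(C)(C)C
F8 | step 7 | tert-butyl 2-(benzyloxy)-6-(2-{[(tert-butyldiphenylsilyl)oxy]methyl}-4,6-dihydroxyphenoxy)-4-methylbenzoate | CC(C)(C)OC(=O)c1c(OCc2ccccc2)cc(C)cc1Oc1c(O)cc(O)cc1CO[Si](c1ccccc1)(c1ccccc1)C(C)(C)C
F9 | step 8 | tert-butyl 2-(benzyloxy)-6-[(trans-6-{[(tert-butyldiphenylsilyl)oxy]methyl}-4-methoxy-2-[(trimethylsilyl)oxy]cyclohexa-2,4-dien-1-yl)oxy]-4-methylbenzoate (racemic) | CC(C)(C)OC(=O)c1c(OCc2ccccc2)cc(C)cc1O[C@@H]1C(O[Si](C)(C)C)=CC(OC)=C[C@H]1CO[Si](c1ccccc1)(c1ccccc1)C(C)(C)C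
F10 | step 8 | tert-butyl 2-(benzyloxy)-6-(2-{[(tert-butyldiphenylsilyl)oxy]methyl}-4-methoxy-6-[(trimethylsilyl)oxy]phenoxy)-4-methylbenzoate | CC(C)(C)OC(=O)c1c(OCc2ccccc2)cc(C)cc1Oc1c(O[Si](C)(C)C)cc(OC)cc1CO[Si](c1ccccc1)(c1ccccc1)C(C)(C)C
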